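## Analysis of the target

The target is a 3-substituted 5,7-dimethoxyphthalide in which arene ring A is fused to γ-lactone ring B and C3 carries an unbranched chain C1'–C6' that ends at C2'' of a 7''-methyl-1,6-dioxaspiro[4.4]nonane (tetrahydrofuran rings C and D joined at the ketal carbon C5''). There are four stereocentres, all S: C3 (benzylic and bound to the lactone oxygen), the carbinol carbons C2'' and C7'', and the spiro carbon C5'', and in the required isomer each alkyl group lies cis to the oxygen of the other ring. C3 is separated from the spiroketal by six methylene groups, so it gets no help from the other three centres and needs its own absolute control. The five-membered spiroketal has little anomeric bias and epimerises at C5'' under acid, so once C5'' is fixed, acid must be kept out; C3–H is benzylic and α to oxygen, and the lactone is an electrophile. Ring A is awkward to reach by substitution of a preformed arene, because the alkyl-bearing carbon C3a is ortho to the carboxyl-bearing C7a while the oxygens at C5 and C7 are meta to each other. That same pattern is the handle: C5 and C7 are 1,3-related across C6 and C7a bears C1, which is the pattern of a cyclohexane-1,3-dione with an ester on the carbon next to one carbonyl. Ring A can therefore be built as a carbocycle from a four-carbon enone unit (C3a, C4, C5, C6) and a malonate (C7a, C7, C1) and aromatised late, with C3 outside the new ring.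

## Retrosynthetic reasoning

**Ring B and the methyl ethers.** The lactone C1–O2 bond of 27 is cut to the ortho-(1-silyloxyalkyl) benzoate 25. Ring B then closes by itself when the silyl group is removed under basic fluoride conditions, and C3–O is never broken. The two O–CH3 bonds go back to the resorcylate 24. Methylating before lactonisation keeps C3 as a non-acidic silyl ether carbon during the basic alkylation.

**Ring A by dehydrogenation.** Arene 24 is the dehydrogenated form of cyclohexane-1,3-dione 21, so two hydrogens (from C3a and C4 or C7a) must be removed. Halogen-based aromatisations release strong acid, which would scramble C5'' and strip the silyl ether. The forward step therefore goes through the bis(silyl) dienol ether 22 and a quinone oxidant under buffered conditions.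

**The key disconnection.** In 21 the bonds C3a–C7a and C6–C7 are cut, giving enone 18 and dimethyl malonate 19. This cut builds the carboxyl carbon C1 and both ring oxygens into ring A with no regiochemical choice to be made. It also leaves C3 as an exocyclic stereocentre that is set beforehand and is insulated from every reacting π system once the conjugate addition has taken place. The forward reaction has to add the malonate to the β-carbon of a γ-silyloxy enone faster than the enone is deprotonated at its γ-position.

**The enone and C3.** Enone 18 comes from alcohol 17 and this from the O-anilino ether 16. The C3=C4 double bond of the enone (undecenone numbering) is a Wittig disconnection to ylide 14 and the α-oxygenated aldehyde 15. The C–O bond at the future C3 is made by amine-catalysed α-aminoxylation of aldehyde 13. This places the oxygen and the stereocentre in one catalytic step, directly on the chain that already carries the spiroketal.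

**The aldehyde.** Aldehyde 13 is unmasked from the terminal alkene 12 by ozonolysis. The alkene survives the organolithium and acid steps that build the spiroketal.

**The spiro centre.** The single epimer 12 is traced to 11, the same spiroketal as a mixture of its two C5'' epimers. No reagent can set C5'' here, so the forward operation is separation of the diastereomers, with the 5R component of 11 returned to the mixture by acid and separated again.

**The spiroketal.** Mixture 11 is opened to the dihydroxy ketone 10, masked as hydrazone 9. The bonds C3''–C4'' and C8''–C9'' on either side of the ketone carbon are cut, giving the acetone hydrazone 6 and the two terminal epoxides 7 and 5. C7'' and C2'' are thus bought as epoxide stereocentres.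

**The long-chain epoxide.** Epoxide 5 goes back to chlorohydrin 4, and this to Grignard reagent 3 (made from bromide 1) and the chiral three-carbon epoxide 2. A copper-catalysed opening transfers the configuration of 2 fully, without a resolution of a racemic epoxide.

## Alternatives that were turned down

Alternative 1: The disconnection is the same pair of C–C bonds flanking C5'', but made on a substrate that already carries the aryl carbinol. In the forward key step, doubly lithiated 6 opens 7 and then the aryl-bearing epoxide A2 in one flask to give the hydrazone diol A1.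
- For: it is the most convergent plan, and three stereocentres arrive as epoxide or carbinol building blocks. On convergence and on the spiroketal part it is as strong as the chosen route, which uses the same hydrazone tactic on the simpler epoxide 5.
- Against: A1 still lacks C1 and ring B. The 3,5-dimethoxyphenyl ring must be carboxylated at C7a, ortho to the carbinol and next to one methoxy group, while directed metalation prefers the position between the two methoxy groups. A halogenation–carbonylation sequence would have to be run with the acid-sensitive spiroketal present. The benzylic stereocentre of A2 also needs its own asymmetric step.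
- Comparison: the chosen strategy gives up some convergence and offers instead an arene whose substitution pattern is fixed by construction, with no late aromatic functionalisation.

Alternative 2: The disconnection is the C5''–O6'' bond of ring D. In the forward key step an electrophilic iodine source adds to C4'' of the ring C enol ether A4, and the tethered C7'' hydroxyl attacks C5'' anti to iodine, giving the iodo-spiroketal A3. Reductive removal of iodine follows.
- For: it is the only plan that sets C5'' kinetically. On this point it is stronger than the chosen route, which relies on separation and recycling.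
- Against: the face of iodine delivery is steered only by the C2'' substituent across the ring, so the bias may be modest. The dihydrofuran A4 is itself acid-labile and needs several steps. Once the iodine is gone, the spiro centre is as prone to acid epimerisation as in any other route, so the kinetic gain can be lost. From the amide of A3 the whole phthalide (aryl ketone, asymmetric reduction, carboxylation) remains to be built.
- Comparison: the chosen strategy accepts an uncontrolled C5'' but reaches the spiroketal in two steps from simple epoxides and spends its effort on ring A and C3.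

Alternative 3: The disconnection is C3a–C3 and C3–O2. In the forward key step the iodo acid A6 couples with the terminal alkyne A7 under palladium–copper catalysis and the carboxylate adds 5-exo-dig to the alkyne, giving the (Z)-alkylidenephthalide A5. Enantioselective hydrogenation of the exocyclic double bond then has to set C3.
- For: the arene is bought with its oxygenation in place, ring A needs no oxidation-level change, and the route is shorter. On step economy it is stronger than the chosen route.
- Against: with alkyl alkynes the 6-endo closure to an isocoumarin competes. C3 would be created last, by hydrogenating a trisubstituted enol-lactone alkene whose only substituent is an unbranched chain, so there is little for a chiral catalyst to distinguish. An error in enantioselectivity at that point cannot be corrected.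
- Comparison: the chosen strategy is longer but sets C3 early, by a catalytic oxygenation whose sense is predictable, and carries it through unchanged.

Key step: step 10

Remark: the 1,6-dioxaspiro[4.4]nonane is taken to have no useful thermodynamic preference at C5'' and to epimerise only under acid; C5'' is therefore fixed by separation and recycling (step 5) and every later step is run without acid.

## Route

Step 1
Reactants: 1 8-bromooct-1-ene; 2 (S)-2-(chloromethyl)oxirane
Product: 4 (S)-1-chloroundec-10-en-2-ol, via oct-7-en-1-ylmagnesium bromide 3 (not isolated)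
Conditions: Mg, THF, reflux; then 2, CuI (10 mol %), THF, −40 → 0 °C; H2O
Reagents that add atoms: none
Why: Copper-catalysed Grignard opening of the epoxide at its unsubstituted carbon is faster than displacement of chloride; the stereocentre of 2 is not touched and becomes C2''.

Step 2
Reactants: 4 (S)-1-chloroundec-10-en-2-ol
Product: 5 (S)-2-(non-8-en-1-yl)oxirane
Conditions: NaOH (powdered), Et2O, rt
Reagents that add atoms: none
Why: Intramolecular Williamson closure (3-exo-tet) of the chlorohydrin; the carbinol carbon keeps its configuration, so the new epoxide is S.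

Step 3
Reactants: 6 acetone N,N-dimethylhydrazone; 7 (S)-2-methyloxirane; 5 (S)-2-(non-8-en-1-yl)oxirane
Product: 9 (2S,8S)-5-(2,2-dimethylhydrazinylidene)heptadec-16-ene-2,8-diol, via mono-adduct hydrazone 8 (not isolated)
Conditions: n-BuLi, THF, −78 → 0 °C; 7, −78 °C → rt; n-BuLi, −78 → 0 °C; 5, −78 °C → rt; H2O
Reagents that add atoms: none
Why: The lithiated hydrazone (aza-enolate) opens terminal epoxides at the CH2 carbon; after the first alkylation the second lithiation takes place at the remaining methyl group, so both arms are attached in one flask (sequential aza-enolate alkylation). C7'' and C2'' are copied unchanged from 7 and 5.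

Step 4
Reactants: 9 (2S,8S)-5-(2,2-dimethylhydrazinylidene)heptadec-16-ene-2,8-diol
Product: 11 (2S,7S)-2-methyl-7-(non-8-en-1-yl)-1,6-dioxaspiro[4.4]nonane (mixture of both C5 epimers), via dihydroxy ketone 10 (not isolated)
Conditions: aq. oxalic acid, Et2O, rt; then PPTS (cat.), CH2Cl2, 4 Å MS, rt; filtration through Et3N-deactivated SiO2
Reagents that add atoms: none
Why: Acid hydrolysis of the hydrazone frees the dihydroxy ketone, which closes twice (5-exo) to the spiroketal under thermodynamic control (hydrazone hydrolysis, then spiroketalisation); the C–O bonds at the two carbinol carbons are not broken, so both stay S, while the spiro carbon is not controlled and both of its epimers should form.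

Step 5
Reactants: 11 (2S,7S)-2-methyl-7-(non-8-en-1-yl)-1,6-dioxaspiro[4.4]nonane (mixture of both C5 epimers)
Product: 12 (2S,5S,7S)-2-methyl-7-(non-8-en-1-yl)-1,6-dioxaspiro[4.4]nonane
Conditions: chromatography on Et3N-deactivated SiO2; 5R fraction: PPTS (cat.), CH2Cl2, rt, then chromatography again; repeated
Reagents that add atoms: none
Why: The two components of 11 are diastereomers and should separate on deactivated silica; PPTS reopens the ketal of the 5R fraction to the oxocarbenium ion and recloses it, which restores the epimeric mixture (acid-catalysed spiroketal epimerisation), so repeated cycles gather the material as 12. Only the bonds to the spiro carbon are broken, so the two carbinol centres are not affected.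

Step 6
Reactants: 12 (2S,5S,7S)-2-methyl-7-(non-8-en-1-yl)-1,6-dioxaspiro[4.4]nonane
Product: 13 8-[(2S,5S,7S)-7-methyl-1,6-dioxaspiro[4.4]nonan-2-yl]octanal
Conditions: O3, CH2Cl2, NaHCO3, −78 °C; then PPh3, −78 °C → rt
Reagents that add atoms: ozone, [O-][O+]=O
Why: Ozonolysis of the monosubstituted alkene with reductive work-up; the ketal carbon has no C–H for ozone to attack, and NaHCO3 keeps the medium free of acid, so C5'' is not disturbed.

Step 7
Reactants: 13 8-[(2S,5S,7S)-7-methyl-1,6-dioxaspiro[4.4]nonan-2-yl]octanal; 14 1-(triphenylphosphoranylidene)propan-2-one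
Product: 16 (S,E)-5-[(phenylamino)oxy]-11-[(2S,5S,7S)-7-methyl-1,6-dioxaspiro[4.4]nonan-2-yl]undec-3-en-2-one, via α-aminoxy aldehyde 15 (not isolated)
Conditions: D-proline (20 mol %), PhNO, CH3CN, −20 °C; then 14, 0 °C → rt
Reagents that add atoms: nitrosobenzene, O=Nc1ccccc1
Why: D-Proline forms the (E)-enamine of 13, and its carboxylic acid directs nitrosobenzene, through oxygen, to the face that gives the 2S aldehyde 15 (organocatalytic α-aminoxylation; L-proline gives the 2R series). The stabilised ylide 14 then olefinates 15 in the same flask before it can enolise (Wittig reaction), giving the E-enone.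

Step 8
Reactants: 16 (S,E)-5-[(phenylamino)oxy]-11-[(2S,5S,7S)-7-methyl-1,6-dioxaspiro[4.4]nonan-2-yl]undec-3-en-2-one
Product: 17 (S,E)-5-hydroxy-11-[(2S,5S,7S)-7-methyl-1,6-dioxaspiro[4.4]nonan-2-yl]undec-3-en-2-one
Conditions: Cu(OAc)2·H2O (30 mol %), EtOH, rt
Reagents that add atoms: none
Why: Cu(OAc)2-catalysed cleavage of the O–N bond of O-anilino ethers is redox-neutral and leaves the enone and the allylic stereocentre alone, unlike dissolving-metal or hydrogenolytic methods.

Step 9
Reactants: 17 (S,E)-5-hydroxy-11-[(2S,5S,7S)-7-methyl-1,6-dioxaspiro[4.4]nonan-2-yl]undec-3-en-2-one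
Product: 18 (S,E)-5-[(tert-butyldimethylsilyl)oxy]-11-[(2S,5S,7S)-7-methyl-1,6-dioxaspiro[4.4]nonan-2-yl]undec-3-en-2-one
Conditions: TBSCl, imidazole, DMF, 0 °C → rt
Reagents that add atoms: tert-butyldimethylsilyl chloride, CC(C)(C)[Si](C)(C)Cl
Why: Standard silylation of a secondary alcohol under basic conditions; the silyl ether blocks oxa-Michael addition, isomerisation to the 1,4-diketone and premature lactonisation in step 10.

Step 10
Reactants: 18 (S,E)-5-[(tert-butyldimethylsilyl)oxy]-11-[(2S,5S,7S)-7-methyl-1,6-dioxaspiro[4.4]nonan-2-yl]undec-3-en-2-one; 19 dimethyl malonate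
Product: 21 methyl 2-{(S)-1-[(tert-butyldimethylsilyl)oxy]-7-[(2S,5S,7S)-7-methyl-1,6-dioxaspiro[4.4]nonan-2-yl]heptyl}-4,6-dioxocyclohexane-1-carboxylate, via Michael adduct 20 (not isolated)
Conditions: 19 (1.1 equiv), NaOMe (0.2 equiv), MeOH, 0 °C → rt; then NaOMe (1.1 equiv), reflux; cold aq. NaH2PO4, extraction, used at once
Reagents that add atoms: none
Why: Methoxide generates the malonate anion, which adds to the β-carbon of the enone and forms the C3a–C7a bond (Michael addition). With a full equivalent of base and heat the methyl group of the new ketone is enolised and attacks one malonate ester, forming the C6–C7 bond with loss of methoxide (Claisen condensation). This closure is 6-exo-trig and gives the carbocycle that becomes ring A; the product is held as its stable dione enolate, which drives the equilibria forward. The closest known reaction type is the synthesis of 5-substituted 4-alkoxycarbonylcyclohexane-1,3-diones from enones and malonates. The ring centres C3a and C7a are formed without control and are erased in step 11, so no lasting stereocentre is created. The selectivity needed is conjugate addition over γ-deprotonation of the enone, which would erode C3; the soft, easily formed malonate anion, the protic solvent, the low temperature and the catalytic amount of base in the first stage favour addition. After the addition C3 is a saturated silyl ether carbon with no acidifying group next to it, so the harsher second stage cannot touch it. The bulky silyl group keeps the oxygen from lactonising onto the malonate esters.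

Step 11
Reactants: 21 methyl 2-{(S)-1-[(tert-butyldimethylsilyl)oxy]-7-[(2S,5S,7S)-7-methyl-1,6-dioxaspiro[4.4]nonan-2-yl]heptyl}-4,6-dioxocyclohexane-1-carboxylate
Product: 24 methyl 2-{(S)-1-[(tert-butyldimethylsilyl)oxy]-7-[(2S,5S,7S)-7-methyl-1,6-dioxaspiro[4.4]nonan-2-yl]heptyl}-4,6-dihydroxybenzoate, via bis(trimethylsilyl) dienol ether 22 (not isolated), via bis(trimethylsilyl) aryl ether 23 (not isolated)
Conditions: TMSCl, LiN(SiMe3)2, THF, −78 → 0 °C; then DDQ, 2,4,6-collidine, PhMe, 0 °C → rt; then K2CO3, MeOH, 0 °C
Reagents that add atoms: none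
Why: O-Silylation with in-situ trapping turns the dione into a 1,3-bis(silyloxy)cyclohexa-1,3-diene, which DDQ aromatises by hydride abstraction from C4 or C3a and loss of a proton (quinone dehydrogenation of silyl enol ethers and cyclohexadienes); every enol ether regioisomer leads to the same arene. Collidine takes up the acidic hydroquinone, so the spiroketal and the secondary silyl ether are not touched, and K2CO3 in MeOH then removes only the aryl silyl groups.

Step 12
Reactants: 24 methyl 2-{(S)-1-[(tert-butyldimethylsilyl)oxy]-7-[(2S,5S,7S)-7-methyl-1,6-dioxaspiro[4.4]nonan-2-yl]heptyl}-4,6-dihydroxybenzoate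
Product: 25 methyl 2-{(S)-1-[(tert-butyldimethylsilyl)oxy]-7-[(2S,5S,7S)-7-methyl-1,6-dioxaspiro[4.4]nonan-2-yl]heptyl}-4,6-dimethoxybenzoate
Conditions: MeI (excess), K2CO3, acetone, reflux
Reagents that add atoms: iodomethane, CI
Why: Williamson O-methylation of both phenols; the hydrogen-bonded hydroxyl next to the ester needs the excess reagent and heat. No acid is involved, and the silyloxy-bearing C3 is not acidic enough for K2CO3.

Step 13
Reactants: 25 methyl 2-{(S)-1-[(tert-butyldimethylsilyl)oxy]-7-[(2S,5S,7S)-7-methyl-1,6-dioxaspiro[4.4]nonan-2-yl]heptyl}-4,6-dimethoxybenzoate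
Product: 27 (S)-5,7-dimethoxy-3-{6-[(2S,5S,7S)-7-methyl-1,6-dioxaspiro[4.4]nonan-2-yl]hexyl}isobenzofuran-1(3H)-one, via hydroxy ester 26 (not isolated)
Conditions: Bu4NF, THF, 0 °C → rt
Reagents that add atoms: none
Why: Fluoride cleaves the Si–O bond and the alkoxide closes ring B by 5-exo-trig acyl substitution at the ortho ester with loss of methoxide (desilylation–lactonisation). The C3–O bond is never broken, so the S configuration set in step 7 is kept.

## Compound list

1 | 8-bromooct-1-ene | C=CCCCCCCBr | starting material
2 | (S)-2-(chloromethyl)oxirane [(S)-epichlorohydrin] | ClC[C@@H]1CO1 | starting material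
3 | oct-7-en-1-ylmagnesium bromide | C=CCCCCCC[Mg]Br | intermediate (not isolated)
4 | (S)-1-chloroundec-10-en-2-ol | ClC[C@@H](O)CCCCCCCC=C | intermediate
5 | (S)-2-(non-8-en-1-yl)oxirane | C=CCCCCCCC[C@H]1CO1 | intermediate
6 | acetone N,N-dimethylhydrazone | CC(C)=NN(C)C | starting material
7 | (S)-2-methyloxirane [(S)-propylene oxide] | C[C@H]1CO1 | starting material
8 | (S)-5-(2,2-dimethylhydrazinylidene)hexan-2-ol (present as its lithium alkoxide) | C[C@H](O)CCC(C)=NN(C)C | intermediate (not isolated)
9 | (2S,8S)-5-(2,2-dimethylhydrazinylidene)heptadec-16-ene-2,8-diol | C[C@H](O)CCC(=NN(C)C)CC[C@@H](O)CCCCCCCC=C | intermediate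
10 | (2S,8S)-2,8-dihydroxyheptadec-16-en-5-one | C[C@H](O)CCC(=O)CC[C@@H](O)CCCCCCCC=C | intermediate (not isolated)
11 | (2S,7S)-2-methyl-7-(non-8-en-1-yl)-1,6-dioxaspiro[4.4]nonane (mixture of the 5S and 5R epimers, spiro centre undefined) | C=CCCCCCCC[C@H]1CCC2(CC[C@H](C)O2)O1 | intermediate
12 | (2S,5S,7S)-2-methyl-7-(non-8-en-1-yl)-1,6-dioxaspiro[4.4]nonane | C=CCCCCCCC[C@H]1CC[C@]2(CC[C@H](C)O2)O1 | intermediate
13 | 8-[(2S,5S,7S)-7-methyl-1,6-dioxaspiro[4.4]nonan-2-yl]octanal | O=CCCCCCCC[C@H]1CC[C@]2(CC[C@H](C)O2)O1 | intermediate
14 | 1-(triphenylphosphoranylidene)propan-2-one | CC(=O)C=P(c1ccccc1)(c1ccccc1)c1ccccc1 | starting material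
15 | (S)-2-[(phenylamino)oxy]-8-[(2S,5S,7S)-7-methyl-1,6-dioxaspiro[4.4]nonan-2-yl]octanal | O=C[C@@H](ONc1ccccc1)CCCCCC[C@H]1CC[C@]2(CC[C@H](C)O2)O1 | intermediate (not isolated)
16 | (S,E)-5-[(phenylamino)oxy]-11-[(2S,5S,7S)-7-methyl-1,6-dioxaspiro[4.4]nonan-2-yl]undec-3-en-2-one | CC(=O)/C=C/[C@@H](ONc1ccccc1)CCCCCC[C@H]1CC[C@]2(CC[C@H](C)O2)O1 | intermediate
17 | (S,E)-5-hydroxy-11-[(2S,5S,7S)-7-methyl-1,6-dioxaspiro[4.4]nonan-2-yl]undec-3-en-2-one | CC(=O)/C=C/[C@@H](O)CCCCCC[C@H]1CC[C@]2(CC[C@H](C)O2)O1 | intermediate
18 | (S,E)-5-[(tert-butyldimethylsilyl)oxy]-11-[(2S,5S,7S)-7-methyl-1,6-dioxaspiro[4.4]nonan-2-yl]undec-3-en-2-one | CC(=O)/C=C/[C@@H](O[Si](C)(C)C(C)(C)C)CCCCCC[C@H]1CC[C@]2(CC[C@H](C)O2)O1 | intermediate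
19 | dimethyl malonate | COC(=O)CC(=O)OC | starting material
20 | dimethyl 2-{(5S)-5-[(tert-butyldimethylsilyl)oxy]-11-[(2S,5S,7S)-7-methyl-1,6-dioxaspiro[4.4]nonan-2-yl]-2-oxoundecan-4-yl}malonate (C4 undefined) | CC(=O)CC(C(C(=O)OC)C(=O)OC)[C@@H](O[Si](C)(C)C(C)(C)C)CCCCCC[C@H]1CC[C@]2(CC[C@H](C)O2)O1 | intermediate (not isolated)
21 | methyl 2-{(S)-1-[(tert-butyldimethylsilyl)oxy]-7-[(2S,5S,7S)-7-methyl-1,6-dioxaspiro[4.4]nonan-2-yl]heptyl}-4,6-dioxocyclohexane-1-carboxylate (ring centres undefined) | COC(=O)C1C(=O)CC(=O)CC1[C@@H](O[Si](C)(C)C(C)(C)C)CCCCCC[C@H]2CC[C@]3(CC[C@H](C)O3)O2 | intermediate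
22 | methyl 6-{(S)-1-[(tert-butyldimethylsilyl)oxy]-7-[(2S,5S,7S)-7-methyl-1,6-dioxaspiro[4.4]nonan-2-yl]heptyl}-2,4-bis[(trimethylsilyl)oxy]cyclohexa-1,3-diene-1-carboxylate (one of the possible dienol ether isomers) | COC(=O)C1=C(O[Si](C)(C)C)C=C(O[Si](C)(C)C)CC1[C@@H](O[Si](C)(C)C(C)(C)C)CCCCCC[C@H]2CC[C@]3(CC[C@H](C)O3)O2 | intermediate (not isolated)
23 | methyl 2-{(S)-1-[(tert-butyldimethylsilyl)oxy]-7-[(2S,5S,7S)-7-methyl-1,6-dioxaspiro[4.4]nonan-2-yl]heptyl}-4,6-bis[(trimethylsilyl)oxy]benzoate | COC(=O)c1c(O[Si](C)(C)C)cc(O[Si](C)(C)C)cc1[C@@H](O[Si](C)(C)C(C)(C)C)CCCCCC[C@H]2CC[C@]3(CC[C@H](C)O3)O2 | intermediate (not isolated)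
24 | methyl 2-{(S)-1-[(tert-butyldimethylsilyl)oxy]-7-[(2S,5S,7S)-7-methyl-1,6-dioxaspiro[4.4]nonan-2-yl]heptyl}-4,6-dihydroxybenzoate | COC(=O)c1c(O)cc(O)cc1[C@@H](O[Si](C)(C)C(C)(C)C)CCCCCC[C@H]2CC[C@]3(CC[C@H](C)O3)O2 | intermediate
25 | methyl 2-{(S)-1-[(tert-butyldimethylsilyl)oxy]-7-[(2S,5S,7S)-7-methyl-1,6-dioxaspiro[4.4]nonan-2-yl]heptyl}-4,6-dimethoxybenzoate | COC(=O)c1c(OC)cc(OC)cc1[C@@H](O[Si](C)(C)C(C)(C)C)CCCCCC[C@H]2CC[C@]3(CC[C@H](C)O3)O2 | intermediate
26 | methyl 2-{(S)-1-hydroxy-7-[(2S,5S,7S)-7-methyl-1,6-dioxaspiro[4.4]nonan-2-yl]heptyl}-4,6-dimethoxybenzoate | COC(=O)c1c(OC)cc(OC)cc1[C@@H](O)CCCCCC[C@H]2CC[C@]3(CC[C@H](C)O3)O2 | intermediate (not isolated)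
27 | (S)-5,7-dimethoxy-3-{6-[(2S,5S,7S)-7-methyl-1,6-dioxaspiro[4.4]nonan-2-yl]hexyl}isobenzofuran-1(3H)-one | COc1cc(OC)c2c(c1)[C@H](CCCCCC[C@H]1CC[C@]3(CC[C@H](C)O3)O1)OC2=O | target

## Step count and least certain steps

Total: 13 steps. The longest linear sequence is 13 steps (from 1 to 27 through steps 1–13).

**Step 10 (key step).** The enone may be deprotonated at its γ-position before the malonate adds, which would lose configuration at C3 or isomerise the enone. The Claisen closure may stall at the Michael adduct. The silyl ether may be cleaved by hot methoxide and the freed alkoxide may lactonise. On work-up the product is a vinylogous acid that could catalyse epimerisation at C5''.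
Fallback: exchange the roles of the two partners; it sets out from 13 and returns at 21. Aldehyde 13 is aminoxylated as in step 7 and olefinated in the same flask with trimethyl phosphonoacetate, LiCl and DBU to give methyl (S,E)-4-[(phenylamino)oxy]-10-[(2S,5S,7S)-7-methyl-1,6-dioxaspiro[4.4]nonan-2-yl]dec-2-enoate F1. Cu(OAc)2 in EtOH gives the hydroxy enoate F2, and TBSCl with imidazole gives the silyl ether F3. Methyl acetoacetate and NaOMe in MeOH then add to F3 to give the pentanedioate adduct F4, whose acetyl methyl group closes onto the chain ester to give the same dione 21. The γ-hydrogen of an enoate is far less acidic than that of the enone, which removes the main threat to C3, at the price of a less reactive acceptor.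

**Step 11.** The silyl dienol ether may hydrolyse back to the dione before it is oxidised. The quinone may over-oxidise the electron-rich product. The hydroquinone by-product may epimerise C5'' if the buffer is insufficient.
Fallback: the classical acidic aromatisation, with the spiro centre corrected at the end; it sets out from 21 and returns at 27. Iodine in refluxing MeOH dehydrogenates 21, and the acid formed removes the silyl group, closes the lactone and equilibrates C5''. This should give mainly (3S)-7-hydroxy-5-methoxy-3-{6-[(2S,7S)-7-methyl-1,6-dioxaspiro[4.4]nonan-2-yl]hexyl}isobenzofuran-1(3H)-one F5 as both spiro epimers. MeI and K2CO3 convert F5 into 27 and its spiro epimer, (S)-5,7-dimethoxy-3-{6-[(2S,5R,7S)-7-methyl-1,6-dioxaspiro[4.4]nonan-2-yl]hexyl}isobenzofuran-1(3H)-one F6. These are separated by preparative HPLC, and F6 is returned to PPTS in CH2Cl2 and separated again.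

**Step 5.** The two non-polar spiro epimers in 11 may not separate cleanly, and an unfavourable equilibrium position would demand many cycles of equilibration and separation.
Fallback: separate at a more polar compound; it sets out from 11 and returns at 13. Ozonolysis of the unseparated mixture 11 with NaBH4 work-up gives 8-[(2S,5S,7S)-7-methyl-1,6-dioxaspiro[4.4]nonan-2-yl]octan-1-ol F7 and its spiro epimer, 8-[(2S,5R,7S)-7-methyl-1,6-dioxaspiro[4.4]nonan-2-yl]octan-1-ol F8. These are separated as alcohols or as crystalline esters. F8 is re-equilibrated with PPTS and separated again, and F7 is oxidised with SO3·pyridine, DMSO and i-Pr2NEt to 13.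

**Step 7.** The α-aminoxy aldehyde may enolise before it is olefinated, lowering the enantiomeric purity. Attack through nitrogen instead of oxygen may compete. The amino acid catalyst may slowly epimerise C5''.
Fallback: an oxygen source that leaves no N–O bond and a catalyst without an acidic group; it sets out from 13 and returns at 17. Dibenzoyl peroxide with (S)-2-tritylpyrrolidine, which shields one enamine face and so should induce in the sense opposite to proline of the same configuration, would give (S)-1-oxo-8-[(2S,5S,7S)-7-methyl-1,6-dioxaspiro[4.4]nonan-2-yl]octan-2-yl benzoate F9. Wittig reaction with 14 gives (S,E)-2-oxo-11-[(2S,5S,7S)-7-methyl-1,6-dioxaspiro[4.4]nonan-2-yl]undec-3-en-5-yl benzoate F10. Methanolysis with K2CO3 in MeOH at 0 °C gives 17.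

## Further compounds

F1 | step 10 | methyl (S,E)-4-[(phenylamino)oxy]-10-[(2S,5S,7S)-7-methyl-1,6-dioxaspiro[4.4]nonan-2-yl]dec-2-enoate | COC(=O)/C=C/[C@@H](ONc1ccccc1)CCCCCC[C@H]1CC[C@]2(CC[C@H](C)O2)O1
F2 | step 10 | methyl (S,E)-4-hydroxy-10-[(2S,5S,7S)-7-methyl-1,6-dioxaspiro[4.4]nonan-2-yl]dec-2-enoate | COC(=O)/C=C/[C@@H](O)CCCCCC[C@H]1CC[C@]2(CC[C@H](C)O2)O1
F3 | step 10 | methyl (S,E)-4-[(tert-butyldimethylsilyl)oxy]-10-[(2S,5S,7S)-7-methyl-1,6-dioxaspiro[4.4]nonan-2-yl]dec-2-enoate | COC(=O)/C=C/[C@@H](O[Si](C)(C)C(C)(C)C)CCCCCC[C@H]1CC[C@]2(CC[C@H](C)O2)O1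
F4 | step 10 | dimethyl 2-acetyl-3-{(S)-1-[(tert-butyldimethylsilyl)oxy]-7-[(2S,5S,7S)-7-methyl-1,6-dioxaspiro[4.4]nonan-2-yl]heptyl}pentanedioate | COC(=O)CC(C(C(C)=O)C(=O)OC)[C@@H](O[Si](C)(C)C(C)(C)C)CCCCCC[C@H]1CC[C@]2(CC[C@H](C)O2)O1
F5 | step 11 | (3S)-7-hydroxy-5-methoxy-3-{6-[(2S,7S)-7-methyl-1,6-dioxaspiro[4.4]nonan-2-yl]hexyl}isobenzofuran-1(3H)-one (both spiro epimers) | COc1cc(O)c2c(c1)[C@H](CCCCCC[C@H]1CCC3(CC[C@H](C)O3)O1)OC2=O
F6 | step 11 | (S)-5,7-dimethoxy-3-{6-[(2S,5R,7S)-7-methyl-1,6-dioxaspiro[4.4]nonan-2-yl]hexyl}isobenzofuran-1(3H)-one | COc1cc(OC)c2c(c1)[C@H](CCCCCC[C@H]1CC[C@@]3(CC[C@H](C)O3)O1)OC2=O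
F7 | step 5 | 8-[(2S,5S,7S)-7-methyl-1,6-dioxaspiro[4.4]nonan-2-yl]octan-1-ol | OCCCCCCCC[C@H]1CC[C@]2(CC[C@H](C)O2)O1
F8 | step 5 | 8-[(2S,5R,7S)-7-methyl-1,6-dioxaspiro[4.4]nonan-2-yl]octan-1-ol | OCCCCCCCC[C@H]1CC[C@@]2(CC[C@H](C)O2)O1
F9 | step 7 | (S)-1-oxo-8-[(2S,5S,7S)-7-methyl-1,6-dioxaspiro[4.4]nonan-2-yl]octan-2-yl benzoate | O=C[C@@H](OC(=O)c1ccccc1)CCCCCC[C@H]1CC[C@]2(CC[C@H](C)O2)O1
F10 | step 7 | (S,E)-2-oxo-11-[(2S,5S,7S)-7-methyl-1,6-dioxaspiro[4.4]nonan-2-yl]undec-3-en-5-yl benzoate | CC(=O)/C=C/[C@@H](OC(=O)c1ccccc1)CCCCCC[C@H]1CC[C@]2(CC[C@H](C)O2)O1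
A1 | alternative 1 | (2S,8S,15S)-15-[(tert-butyldimethylsilyl)oxy]-15-(3,5-dimethoxyphenyl)-5-(2,2-dimethylhydrazinylidene)pentadecane-2,8-diol | COc1cc(OC)cc(c1)[C@@H](O[Si](C)(C)C(C)(C)C)CCCCCC[C@H](O)CCC(=NN(C)C)CC[C@H](C)O
A2 | alternative 1 | tert-butyl{[(S)-1-(3,5-dimethoxyphenyl)-7-[(S)-oxiran-2-yl]heptyl]oxy}dimethylsilane | COc1cc(OC)cc(c1)[C@@H](O[Si](C)(C)C(C)(C)C)CCCCCC[C@H]1CO1
A3 | alternative 2 | 7-[(2S,4S,5S,7S)-4-iodo-7-methyl-1,6-dioxaspiro[4.4]nonan-2-yl]-N-methoxy-N-methylheptanamide | CON(C)C(=O)CCCCCC[C@H]1C[C@H](I)[C@]3(CC[C@H](C)O3)O1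
A4 | alternative 2 | 7-{(2S)-5-[(3S)-3-hydroxybutyl]-2,3-dihydrofuran-2-yl}-N-methoxy-N-methylheptanamide | CON(C)C(=O)CCCCCC[C@H]1CC=C(CC[C@H](C)O)O1
A5 | alternative 3 | (Z)-5,7-dimethoxy-3-{6-[(2S,5S,7S)-7-methyl-1,6-dioxaspiro[4.4]nonan-2-yl]hexylidene}isobenzofuran-1(3H)-one | COc1cc(OC)c2c(c1)/C(=C/CCCCC[C@H]1CC[C@]3(CC[C@H](C)O3)O1)OC2=O
A6 | alternative 3 | 2-iodo-4,6-dimethoxybenzoic acid | COc1cc(OC)c(C(=O)O)c(I)c1
A7 | alternative 3 | (2S,5S,7S)-2-(hept-6-yn-1-yl)-7-methyl-1,6-dioxaspiro[4.4]nonane | C#CCCCCC[C@H]1CC[C@]2(CC[C@H](C)O2)O1
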